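**Retrosynthetic overview**
- Feature: in the 2,3-dihydro-1,4-benzodioxine the adjacent arene carbons C8a and C4a of ring B (the benzene ring of the bicycle) carry O1 and O4, so O1–C2(aryl)–C3(methyl)–O4 is a four-atom tether between two ynol ether alkynes.
- Key disconnection: ring B and the dioxane ring open together by a retro-[2+2+2] (C4a–C8a, C7–C8, C5–C6) to the (1R,2R) bis(ynol ether) (ethynyl on the benzylic oxygen, trimethylsilylethynyl on the other) plus 3,3-diethoxyprop-1-yne. The silyl group places the acetal at C7 and is the handle for the C5 methoxy group (ICl, then CuI/NaOMe).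
- Side chain: acetal → aldehyde → Horner–Wadsworth–Emmons ester → allylic alcohol.
- Diyne: two different halovinyl ethers are installed with potassium alkoxides, a (Z)-2-chlorovinyl ether on the lactate oxygen and a 1,2-dichlorovinyl ether on the benzylic oxygen. One amide-base/Me3SiCl/n-BuLi operation turns the first into the silylalkyne and the second into the terminal alkyne, so no protecting group is needed and no alkoxide, fluoride or acid meets a finished ynol ether.
- Stereocentres and ring order: C3 from methyl (R)-lactate, C2 by Felkin–Anh reduction of the aryl ketone; the trimethoxyphenyl ring is bought, the dioxane ring and ring B form together in the key step.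

Key step: step 7

Remark: benzodioxine locants are counted from O1 on the aryl-bearing carbon (O1, C2, C3, O4, C4a, C5–C8, C8a) for every compound. The bis(ynol ether) is assumed to be kept at or below room temperature and used at once.

Step 1
Reactants: 1 methyl (R)-lactate
Product: 2 (2R)-2-hydroxy-1-(morpholin-4-yl)propan-1-one
Conditions: morpholine (3 equiv), neat, 85 °C
Reagents that add atoms: morpholine, C1COCCN1
Why: aminolysis of the ester gives the morpholine amide (a ketone precursor toward Grignard reagents) and no base able to enolise the stereocentre is present.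

Step 2
Reactants: 2 (2R)-2-hydroxy-1-(morpholin-4-yl)propan-1-one, 3 (Z)-1,2-dichloroethene
Product: 4 (2R)-2-{[(Z)-2-chloroethenyl]oxy}-1-(morpholin-4-yl)propan-1-one
Conditions: KH, THF, 0 °C; then 3, 0 °C to rt, argon
Reagents that add atoms: none
Why: base-induced anti-elimination of HCl from the cis-dihalide gives chloroacetylene, formed and consumed in solution, and the potassium alkoxide adds trans across it to give the (Z)-2-chlorovinyl ether (alkoxide addition to a haloacetylene); the amide α-C–H is too weakly acidic to epimerise.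

Step 3
Reactants: 5 5-bromo-1,2,3-trimethoxybenzene, 4 (2R)-2-{[(Z)-2-chloroethenyl]oxy}-1-(morpholin-4-yl)propan-1-one
Product: 7 (2R)-2-{[(Z)-2-chloroethenyl]oxy}-1-(3,4,5-trimethoxyphenyl)propan-1-one, via arylmagnesium bromide 6 (not isolated)
Conditions: Mg, THF, reflux; then 4, THF, 0 °C to rt; aq. NH4Cl
Reagents that add atoms: none
Why: Grignard acylation by a morpholine amide stops at the ketone because the tetrahedral magnesium adduct persists until work-up; the vinyl chloride and the stereocentre are inert.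

Step 4
Reactants: 7 (2R)-2-{[(Z)-2-chloroethenyl]oxy}-1-(3,4,5-trimethoxyphenyl)propan-1-one
Product: 8 (1R,2R)-2-{[(Z)-2-chloroethenyl]oxy}-1-(3,4,5-trimethoxyphenyl)propan-1-ol
Conditions: LiBH(s-Bu)3, THF, −78 °C; then NaOH, H2O2
Reagents that add atoms: none
Why: Felkin–Anh-controlled reduction: with the poorly chelating vinyl ether oxygen anti to the bulky hydride, attack past the α-hydrogen should set C1 as (R), giving the threo (1R,2R) alcohol; any erythro isomer would be removed by chromatography.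

Step 5
Reactants: 8 (1R,2R)-2-{[(Z)-2-chloroethenyl]oxy}-1-(3,4,5-trimethoxyphenyl)propan-1-ol, 9 trichloroethene
Product: 10 5-[(1R,2R)-2-{[(Z)-2-chloroethenyl]oxy}-1-{[(E)-1,2-dichloroethenyl]oxy}propyl]-1,2,3-trimethoxybenzene
Conditions: KH, THF, 0 °C to rt; then 9, −50 °C to rt
Reagents that add atoms: none
Why: the potassium alkoxide adds trans to dichloroacetylene formed in situ from trichloroethene (alkoxide dichlorovinylation), giving the (E)-1,2-dichlorovinyl ether; the neighbouring chlorovinyl ether needs an amide base to eliminate and should be inert here.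

Step 6
Reactants: 10 5-[(1R,2R)-2-{[(Z)-2-chloroethenyl]oxy}-1-{[(E)-1,2-dichloroethenyl]oxy}propyl]-1,2,3-trimethoxybenzene
Product: 14 5-[(1R,2R)-1-(ethynyloxy)-2-{[(trimethylsilyl)ethynyl]oxy}propyl]-1,2,3-trimethoxybenzene, via lithium acetylide chloroalkyne 11 (not isolated), via silylalkyne chloroalkyne 12 (not isolated), via silylalkyne lithium acetylide 13 (not isolated)
Conditions: LiN(i-Pr)2 (3.1 equiv), THF, −78 to −20 °C; Me3SiCl (1.2 equiv), −78 °C; n-BuLi (4.5 equiv, 3 equiv are taken up by HN(i-Pr)2), −78 °C; pH 7 buffer (NaH2PO4/Na2HPO4), −78 to 0 °C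
Reagents that add atoms: chlorotrimethylsilane, C[Si](C)(C)Cl
Why: base-induced dehydrohalogenation of halovinyl ethers to ynol ethers: the amide base takes the 2-chlorovinyl ether to its lithium acetylide (then silylated) but the 1,2-dichlorovinyl ether only to the chloroalkynyl ether, which n-BuLi converts by chlorine–lithium exchange into the acetylide that is protonated on quench.

Step 7
Reactants: 14 5-[(1R,2R)-1-(ethynyloxy)-2-{[(trimethylsilyl)ethynyl]oxy}propyl]-1,2,3-trimethoxybenzene, 15 3,3-diethoxyprop-1-yne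
Product: 16 (2R,3R)-7-(diethoxymethyl)-3-methyl-5-(trimethylsilyl)-2-(3,4,5-trimethoxyphenyl)-2,3-dihydro-1,4-benzodioxine
Conditions: Cp*RuCl(cod) (10 mol %), 15 (4 equiv), ClCH2CH2Cl, 20 °C, 14 added over 2 h
Reagents that add atoms: none
Why: Proposed new method: the two tethered ynol ether alkynes should couple oxidatively on the Cp*RuCl fragment to a ruthenacyclopentadiene (C4a–C8a), 3,3-diethoxyprop-1-yne then inserts at the unsubstituted α-carbon (C7–C8) and reductive elimination forms C5–C6 and releases the arene. The closest known reaction type is the Cp*RuCl(cod)-catalysed [2+2+2] cycloaddition of tethered α,ω-diynes with terminal alkynes, in which silylalkynes and alkoxyalkynes are each tolerated; a diyne whose two alkynes are both ynol ethers and whose O–C–C–O tether closes a 1,4-dioxane has not been shown. The dioxane ring closes in the metal-mediated oxidative cyclisation, as the six-membered ring fused to the metallacycle, and the benzene ring closes by alkyne insertion followed by reductive elimination. No stereocentre is formed, and C2 and C3 keep the (R,R) configuration of 14 because neither is touched. The step needs cross- over homo-cyclotrimerisation, secured by slow addition of 14 to excess 15, and regioselective insertion, secured by the Me3Si group, which shields its own terminus so that the acetal-bearing carbon bonds to C8 and ends at C7, meta to silicon. Room temperature is needed because secondary and benzylic ynol ethers break down on heating by retro-ene and sigmatropic pathways.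

Step 8
Reactants: 16 (2R,3R)-7-(diethoxymethyl)-3-methyl-5-(trimethylsilyl)-2-(3,4,5-trimethoxyphenyl)-2,3-dihydro-1,4-benzodioxine
Product: 17 (2R,3R)-7-(diethoxymethyl)-5-iodo-3-methyl-2-(3,4,5-trimethoxyphenyl)-2,3-dihydro-1,4-benzodioxine
Conditions: ICl (1.05 equiv), CH2Cl2, −78 °C; aq. Na2S2O3/NaHCO3 at −78 °C
Reagents that add atoms: iodine monochloride, ClI
Why: electrophilic ipso-iododesilylation at C5, favoured by the β-silicon effect and the ortho oxygen O4; low temperature and one equivalent of ICl should limit iodination of the trimethoxyphenyl ring, and the cold basic quench keeps the acetal.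

Step 9
Reactants: 17 (2R,3R)-7-(diethoxymethyl)-5-iodo-3-methyl-2-(3,4,5-trimethoxyphenyl)-2,3-dihydro-1,4-benzodioxine
Product: 19 (2R,3R)-5-methoxy-3-methyl-2-(3,4,5-trimethoxyphenyl)-2,3-dihydro-1,4-benzodioxine-7-carbaldehyde, via methoxy acetal 18 (not isolated)
Conditions: CuI (20 mol %), NaOMe, MeOH/DMF, 100 °C; then 1 M HCl, THF, rt
Reagents that add atoms: sodium methoxide, [Na+].[O-]C; water, O
Why: Ullmann-type copper-catalysed methoxylation of the aryl iodide, to which the acetal is inert, followed by acid hydrolysis of the diethyl acetal; the trans-benzodioxane is the thermodynamic isomer and is not at risk.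

Step 10
Reactants: 19 (2R,3R)-5-methoxy-3-methyl-2-(3,4,5-trimethoxyphenyl)-2,3-dihydro-1,4-benzodioxine-7-carbaldehyde, 20 triethyl phosphonoacetate
Product: 21 ethyl (E)-3-[(2R,3R)-5-methoxy-3-methyl-2-(3,4,5-trimethoxyphenyl)-2,3-dihydro-1,4-benzodioxin-7-yl]prop-2-enoate
Conditions: NaH, THF, 0 °C to rt
Reagents that add atoms: none
Why: Horner–Wadsworth–Emmons olefination with a stabilised phosphonate gives the (E)-cinnamate.

Step 11
Reactants: 21 ethyl (E)-3-[(2R,3R)-5-methoxy-3-methyl-2-(3,4,5-trimethoxyphenyl)-2,3-dihydro-1,4-benzodioxin-7-yl]prop-2-enoate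
Product: 22 (E)-3-[(2R,3R)-5-methoxy-3-methyl-2-(3,4,5-trimethoxyphenyl)-2,3-dihydro-1,4-benzodioxin-7-yl]prop-2-en-1-ol
Conditions: i-Bu2AlH (2.5 equiv), CH2Cl2, −78 °C; aq. KNaC4H4O6
Reagents that add atoms: none
Why: 1,2-reduction of the α,β-unsaturated ester by i-Bu2AlH gives the (E)-allylic alcohol and leaves the alkene and the aryl ethers alone.

**Compound list**
1 | methyl (R)-lactate | COC(=O)[C@@H](C)O | starting material
2 | (2R)-2-hydroxy-1-(morpholin-4-yl)propan-1-one | O=C(N1CCOCC1)[C@@H](C)O | intermediate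
3 | (Z)-1,2-dichloroethene | Cl/C=C\Cl | starting material
4 | (2R)-2-{[(Z)-2-chloroethenyl]oxy}-1-(morpholin-4-yl)propan-1-one | O=C(N1CCOCC1)[C@@H](C)O/C=C\Cl | intermediate
5 | 5-bromo-1,2,3-trimethoxybenzene | COc1cc(Br)cc(OC)c1OC | starting material
6 | (3,4,5-trimethoxyphenyl)magnesium bromide | COc1cc([Mg]Br)cc(OC)c1OC | intermediate (not isolated)
7 | (2R)-2-{[(Z)-2-chloroethenyl]oxy}-1-(3,4,5-trimethoxyphenyl)propan-1-one | COc1cc(C(=O)[C@@H](C)O/C=C\Cl)cc(OC)c1OC | intermediate
8 | (1R,2R)-2-{[(Z)-2-chloroethenyl]oxy}-1-(3,4,5-trimethoxyphenyl)propan-1-ol | COc1cc([C@H]([C@@H](C)O/C=C\Cl)O)cc(OC)c1OC | intermediate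
9 | trichloroethene | ClC=C(Cl)Cl | starting material
10 | 5-[(1R,2R)-2-{[(Z)-2-chloroethenyl]oxy}-1-{[(E)-1,2-dichloroethenyl]oxy}propyl]-1,2,3-trimethoxybenzene | COc1cc([C@H]([C@@H](C)O/C=C\Cl)O/C(Cl)=C\Cl)cc(OC)c1OC | intermediate
11 | lithium 2-{[(1R,2R)-1-[(chloroethynyl)oxy]-1-(3,4,5-trimethoxyphenyl)propan-2-yl]oxy}ethyn-1-ide | COc1cc([C@H]([C@@H](C)OC#C[Li])OC#CCl)cc(OC)c1OC | intermediate (not isolated)
12 | 5-[(1R,2R)-1-[(chloroethynyl)oxy]-2-{[(trimethylsilyl)ethynyl]oxy}propyl]-1,2,3-trimethoxybenzene | COc1cc([C@H]([C@@H](C)OC#C[Si](C)(C)C)OC#CCl)cc(OC)c1OC | intermediate (not isolated)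
13 | lithium 2-{[(1R,2R)-1-(3,4,5-trimethoxyphenyl)-2-{[(trimethylsilyl)ethynyl]oxy}propyl]oxy}ethyn-1-ide | COc1cc([C@H]([C@@H](C)OC#C[Si](C)(C)C)OC#C[Li])cc(OC)c1OC | intermediate (not isolated)
14 | 5-[(1R,2R)-1-(ethynyloxy)-2-{[(trimethylsilyl)ethynyl]oxy}propyl]-1,2,3-trimethoxybenzene | COc1cc([C@H]([C@@H](C)OC#C[Si](C)(C)C)OC#C)cc(OC)c1OC | intermediate
15 | 3,3-diethoxyprop-1-yne | C#CC(OCC)OCC | starting material
16 | (2R,3R)-7-(diethoxymethyl)-3-methyl-5-(trimethylsilyl)-2-(3,4,5-trimethoxyphenyl)-2,3-dihydro-1,4-benzodioxine | COc1cc([C@H]2Oc3cc(C(OCC)OCC)cc([Si](C)(C)C)c3O[C@@H]2C)cc(OC)c1OC | intermediate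
17 | (2R,3R)-7-(diethoxymethyl)-5-iodo-3-methyl-2-(3,4,5-trimethoxyphenyl)-2,3-dihydro-1,4-benzodioxine | COc1cc([C@H]2Oc3cc(C(OCC)OCC)cc(I)c3O[C@@H]2C)cc(OC)c1OC | intermediate
18 | (2R,3R)-7-(diethoxymethyl)-5-methoxy-3-methyl-2-(3,4,5-trimethoxyphenyl)-2,3-dihydro-1,4-benzodioxine | COc1cc([C@H]2Oc3cc(C(OCC)OCC)cc(OC)c3O[C@@H]2C)cc(OC)c1OC | intermediate (not isolated)
19 | (2R,3R)-5-methoxy-3-methyl-2-(3,4,5-trimethoxyphenyl)-2,3-dihydro-1,4-benzodioxine-7-carbaldehyde | COc1cc([C@H]2Oc3cc(C=O)cc(OC)c3O[C@@H]2C)cc(OC)c1OC | intermediate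
20 | triethyl phosphonoacetate | CCOC(=O)CP(=O)(OCC)OCC | starting material
21 | ethyl (E)-3-[(2R,3R)-5-methoxy-3-methyl-2-(3,4,5-trimethoxyphenyl)-2,3-dihydro-1,4-benzodioxin-7-yl]prop-2-enoate | COc1cc([C@H]2Oc3cc(/C=C/C(=O)OCC)cc(OC)c3O[C@@H]2C)cc(OC)c1OC | intermediate
22 | (E)-3-[(2R,3R)-5-methoxy-3-methyl-2-(3,4,5-trimethoxyphenyl)-2,3-dihydro-1,4-benzodioxin-7-yl]prop-2-en-1-ol | COc1cc([C@H]2Oc3cc(/C=C/CO)cc(OC)c3O[C@@H]2C)cc(OC)c1OC | target

Total step count: 11. Longest linear sequence: 11 steps (1 to 22).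

**Steps most likely to fail**

Step 7. The oxidative coupling of two donor-substituted alkynes across a six-membered tether may be slower than oligomerisation of 14 or cyclotrimerisation of 15, and the ynol ethers may hydrate or rearrange before they are consumed. The fallback builds the benzodioxane by known aryl ether chemistry; it sets out from Grignard reagent 6 and comes back at 21. Ethyl (S)-lactate and morpholine give (2S)-2-hydroxy-1-(morpholin-4-yl)propan-1-one F1, which with excess 6 gives (2S)-2-hydroxy-1-(3,4,5-trimethoxyphenyl)propan-1-one F2. Mitsunobu etherification (PPh3, diisopropyl azodicarboxylate) with 3,4-dihydroxy-5-methoxybenzaldehyde should engage the more acidic 4-hydroxyl and invert the carbinol carbon, giving 3-hydroxy-5-methoxy-4-{[(2R)-1-oxo-1-(3,4,5-trimethoxyphenyl)propan-2-yl]oxy}benzaldehyde F3. Wittig olefination of the aldehyde with Ph3P=CHCO2Et gives ethyl (E)-3-(3-hydroxy-5-methoxy-4-{[(2R)-1-oxo-1-(3,4,5-trimethoxyphenyl)propan-2-yl]oxy}phenyl)prop-2-enoate F4, and NaBH4 reduces the ketone to ethyl (E)-3-(3-hydroxy-4-{[(2R)-1-hydroxy-1-(3,4,5-trimethoxyphenyl)propan-2-yl]oxy}-5-methoxyphenyl)prop-2-enoate F5. Acid (TsOH, toluene, 80 °C) ionises the benzylic alcohol and the ortho phenol closes the dioxane ring to the thermodynamically preferred trans isomer, which is 21.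

Step 6. The chloroalkynyl ether must survive beside the amide base while the chlorovinyl ether eliminates; halogen–lithium scrambling between the two termini or amination of the chloroalkyne would put silicon on the wrong alkyne or destroy it. The fallback separates the two ynol ether syntheses; it sets out from 8 and comes back at 14. LiN(i-Pr)2 (3.2 equiv) and then Me3SiCl convert 8 into (1R,2R)-1-(3,4,5-trimethoxyphenyl)-1-(trimethylsilyloxy)-2-{[(trimethylsilyl)ethynyl]oxy}propane F6. Brief treatment with citric acid in MeOH at 0 °C removes only the O-silyl group to give (1R,2R)-1-(3,4,5-trimethoxyphenyl)-2-{[(trimethylsilyl)ethynyl]oxy}propan-1-ol F7. The alkoxide is generated with KN(SiMe3)2 at −78 °C and trapped at once with trichloroethene 9 to give 5-[(1R,2R)-1-{[(E)-1,2-dichloroethenyl]oxy}-2-{[(trimethylsilyl)ethynyl]oxy}propyl]-1,2,3-trimethoxybenzene F8; n-BuLi at −78 °C and a buffered quench then give 14.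

Step 8. Electrophilic iodination of the electron-rich trimethoxyphenyl ring may compete with ipso attack at C5, and the acid released may open the acetal. The fallback avoids electrophilic halogenation; it sets out from 16 and comes back at 18. Protodesilylation with HCl in dry EtOH gives (2R,3R)-7-(diethoxymethyl)-3-methyl-2-(3,4,5-trimethoxyphenyl)-2,3-dihydro-1,4-benzodioxine F9. Sterically controlled C–H borylation ([Ir(OMe)(cod)]2, 4,4′-di-tert-butyl-2,2′-bipyridine, B2pin2) should take place at C5–H, the only arene C–H flanked by no carbon substituent, to give 2-[(2R,3R)-7-(diethoxymethyl)-3-methyl-2-(3,4,5-trimethoxyphenyl)-2,3-dihydro-1,4-benzodioxin-5-yl]-4,4,5,5-tetramethyl-1,3,2-dioxaborolane F10. Oxidation with NaBO3 gives (2R,3R)-7-(diethoxymethyl)-3-methyl-2-(3,4,5-trimethoxyphenyl)-2,3-dihydro-1,4-benzodioxin-5-ol F11, and MeI/K2CO3 gives 18, which is hydrolysed as in step 9.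

**Further compounds**
F1 | step 7 | (2S)-2-hydroxy-1-(morpholin-4-yl)propan-1-one | O=C(N1CCOCC1)[C@H](C)O
F2 | step 7 | (2S)-2-hydroxy-1-(3,4,5-trimethoxyphenyl)propan-1-one | COc1cc(C(=O)[C@H](C)O)cc(OC)c1OC
F3 | step 7 | 3-hydroxy-5-methoxy-4-{[(2R)-1-oxo-1-(3,4,5-trimethoxyphenyl)propan-2-yl]oxy}benzaldehyde | COc1cc(C(=O)[C@@H](C)Oc2c(O)cc(C=O)cc2OC)cc(OC)c1OC
F4 | step 7 | ethyl (E)-3-(3-hydroxy-5-methoxy-4-{[(2R)-1-oxo-1-(3,4,5-trimethoxyphenyl)propan-2-yl]oxy}phenyl)prop-2-enoate | COc1cc(C(=O)[C@@H](C)Oc2c(O)cc(/C=C/C(=O)OCC)cc2OC)cc(OC)c1OC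
F5 | step 7 | ethyl (E)-3-(3-hydroxy-4-{[(2R)-1-hydroxy-1-(3,4,5-trimethoxyphenyl)propan-2-yl]oxy}-5-methoxyphenyl)prop-2-enoate | COc1cc(C(O)[C@@H](C)Oc2c(O)cc(/C=C/C(=O)OCC)cc2OC)cc(OC)c1OC
F6 | step 6 | (1R,2R)-1-(3,4,5-trimethoxyphenyl)-1-(trimethylsilyloxy)-2-{[(trimethylsilyl)ethynyl]oxy}propane | COc1cc([C@H]([C@@H](C)OC#C[Si](C)(C)C)O[Si](C)(C)C)cc(OC)c1OC
F7 | step 6 | (1R,2R)-1-(3,4,5-trimethoxyphenyl)-2-{[(trimethylsilyl)ethynyl]oxy}propan-1-ol | COc1cc([C@H]([C@@H](C)OC#C[Si](C)(C)C)O)cc(OC)c1OC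
F8 | step 6 | 5-[(1R,2R)-1-{[(E)-1,2-dichloroethenyl]oxy}-2-{[(trimethylsilyl)ethynyl]oxy}propyl]-1,2,3-trimethoxybenzene | COc1cc([C@H]([C@@H](C)OC#C[Si](C)(C)C)O/C(Cl)=C\Cl)cc(OC)c1OC
F9 | step 8 | (2R,3R)-7-(diethoxymethyl)-3-methyl-2-(3,4,5-trimethoxyphenyl)-2,3-dihydro-1,4-benzodioxine | COc1cc([C@H]2Oc3cc(C(OCC)OCC)ccc3O[C@@H]2C)cc(OC)c1OC
F10 | step 8 | 2-[(2R,3R)-7-(diethoxymethyl)-3-methyl-2-(3,4,5-trimethoxyphenyl)-2,3-dihydro-1,4-benzodioxin-5-yl]-4,4,5,5-tetramethyl-1,3,2-dioxaborolane | COc1cc([C@H]2Oc3cc(C(OCC)OCC)cc(B4OC(C)(C)C(C)(C)O4)c3O[C@@H]2C)cc(OC)c1OC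
F11 | step 8 | (2R,3R)-7-(diethoxymethyl)-3-methyl-2-(3,4,5-trimethoxyphenyl)-2,3-dihydro-1,4-benzodioxin-5-ol | COc1cc([C@H]2Oc3cc(C(OCC)OCC)cc(O)c3O[C@@H]2C)cc(OC)c1OC
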